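Time was the first thing I held against the readings: by 6.3 min the oak run had almost stopped rising, at 0.3449 M of target, less than either charge.

| flask | substrate | partner | time |
|---|---|---|---|
| oak | 0.800 M | 0.960 M |  |
| ash | 0.480 M | 0.640 M |  |
| birch | 0.800 M | 2.90 M |  |
| larch | 2.40 M | 0.960 M |  |
| cedar | 2.40 M | 2.90 M | 6.3 min |

| run | time / min | [target] / M |
|---|---|---|
| oak run | 0.48 | 0.0976 |
| oak run | 1.5 | 0.2140 |
| oak run | 2.8 | 0.2870 |
| oak run | 4.4 | 0.3276 |
| oak run | 6.3 | 0.3449 |
| ash run | 0.48 | 0.0421 |
| ash run | 1.5 | 0.1037 |
| ash run | 2.8 | 0.1401 |
| ash run | 4.4 | 0.1634 |
| ash run | 6.3 | 0.1769 |
| birch run | 0.48 | 0.2010 |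
| birch run | 1.5 | 0.4097 |
| birch run | 2.8 | 0.5104 |
| birch run | 4.4 | 0.5574 |
| birch run | 6.3 | 0.5699 |
| larch run | 0.48 | 0.2147 |
| larch run | 1.5 | 0.4582 |
| larch run | 2.8 | 0.5821 |
| larch run | 4.4 | 0.6267 |
| larch run | 6.3 | 0.6409 |

(each reading ± 0.002 M)

- the exponent of [substrate] in the starting rate at the charge of the oak run (at the point where two percent of the substrate have become target) (one fixed amount of target, the same in the runs compared)
- the exponent of [partner] in the starting rate at the charge of the oak run (at the point where two percent of the substrate have become target)
- target in the cedar run at 6.3 min, as a share of the substrate charged

- Overall: substrate + partner -> target.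
- Constant volume, constant temperature.
- The analysis sees a species whether free or bound.
- "The second partner" is partner.
- An order is taken over about fifteen percent of the charge, up and down.

I built the flask one process at a time. With the main step alone, the first reading of the oak run gives a rate constant of about

k = 0.265 /M/min

and second-order integration with this k puts the oak run at 0.518 M by 6.3 min, more than the reading. The same reckoning puts the cedar run at 2.12 M, or 88.3% of its substrate, and I distrusted that figure after the oak comparison.

So I added a first-order loss of partner, which competes with the main step. Dividing the two rate equations removes time, and if the partner is counted as gone at the last reading, one quantity remains: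

c = ([partner] charged − [target]) / ln([substrate] charged / ([substrate] charged − [target]))

I called c the break-even substrate, the [substrate] at which partner is lost as fast as it is used, a selectivity factor that carries a unit. The oak run reads 1.09 M and the larch run, with the same partner charge, 1.03 M. One Newton step from half the cedar substrate, using the oak value, lowered the cedar run to

[target] = 1.69 M, or 70.6%.

The rest of the flask showed in the birch run. There the partner charge went up 3.02 times over the oak run but the first reading went up 2.06 times, and c read 1.87 M, more than in the oak run. The cedar run has the birch partner charge, so the same Newton step with the birch value gave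

[target] = 1.36 M, or 56.6%.

The birch quotient counts unspent partner as lost, so I committed to a little above that share.

The forecast gave orders of 0.86 in substrate and 0.85 in partner and 61% for the cedar run, between 57% and 65%, reading the curves thus: “The plateaus look like equilibrium, not completion”.

The cedar run gave 61.0% of its substrate as target, and at the charge of the oak run the orders came to 0.91 in substrate and 0.87 in partner, from these steps:

    substrate + partner → target (0.4500 /M/min)
    target + partner → side product (0.04644 /M/min)
    substrate + partner ⇌ idle substrate-reagent adduct, settled at all times (0.2890 /M)
    partner → lost reagent (0.3792 /min)

The partner loss stands there with 0.379 /min, and its ratio to the main constant is 0.843 M. Read from the result, the cedar run has c = 1.52 M, more than the oak value of 1.09 M and less than the birch value of 1.87 M. The ash run, read the same way, has c = 1.01 M.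

The runs stem from a simulated flask on assumed constants; noise was put on by code.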